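In a one-step world, with J going to L and to X side by side, each first order, the share of L in L plus X stays put and no vessel beats another. The red run refuses this: its share falls from 82.9% at 0.417 min to 38.5% at 5.00 min.

| setting | red | amber | grey | Saturday's | Sunday's | Friday's | Monday's |
|---|---|---|---|---|---|---|---|
| J | 0.14 M | 0.070 M | 0.11 M | 0.14 M | 0.14 M (fed, over 2.50 min) | 0.14 M | 0.14 M |
| E | 0.70 equiv | 0.70 equiv | 0.70 equiv | 0.700 equiv | 0.700 equiv | 0.700 equiv | 0.700 equiv (fed, over 2.50 min) |
| remark | run made earlier | run made earlier | run made earlier | a closed flask charged with all of it at once and left for 5.0 min | a stirred flask in which J is dosed at a steady rate over 2.50 min without added volume, worked up at 5.0 min | a single well-mixed tank run continuously and read at steady state, 5.0 min in it on average | all but E at the start; E goes in evenly over 2.50 min, the run ends at 5.0 min |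
| time |  |  |  | 5.0 min | 5.0 min |  | 5.0 min |

- red (time / min: L / %, X / %): 0.417: 34, 7; 0.833: 30, 10; 1.33: 31, 15; 2.50: 30, 25; 5.00: 25, 40
- amber (time / min: L / %, X / %): 0.667: 39, 8; 1.33: 34, 11; 2.00: 32, 17; 2.50: 30, 19; 3.00: 31, 20
- grey (time / min: L / %, X / %): 0.250: 33, 3; 0.833: 34, 9; 1.33: 30, 12; 2.00: 27, 18; 3.00: 27, 27

(scatter of a reading: 1.5 percentage points)

- the stated concentrations are those of everything mixed, before any reaction; amounts are the same in each set-up
- the analysis behind the earlier runs scatters by 1.5 percentage points, standard deviation
- the feed brings no volume worth counting
- the earlier runs were made in a closed, stirred flask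

* the set-up with the highest share of L in all that became L or X, at the outlet or at the end ("none" if the first two lie within 2 percentage points) (Saturday's / Sunday's / Friday's / Monday's / none)
* share of L in all that became L or X, at the outlet or at the end, Saturday's
* share of L in all that became L or X, at the outlet or at the end, Sunday's
* share of L in all that became L or X, at the outlet or at the end, Friday's
* share of L in all that became L or X, at the outlet or at the end, Monday's

Turn the question round. Lowering E gains nothing if the pace of X takes no notice of E, and then red and amber, at half the concentration, should show equal percentages of X at equal times. At 2.50 min they read 25% and 19%, a gap of 6 percentage points, or 2.83 standard deviations of a difference.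

So we write the balance of E, the limiting reagent at 0.700 equiv: E not yet in X is 0.7 of the J charged, less X. X's pace, in fractions of the J charged, divided by L and by that balance, is our drain constant, 0.582 /min, read from red between 2.50 min and 5.00 min. Amber, read between 1.33 min and 3.00 min, gives 0.304 /min, about half of red's, as its concentration asks.

In Friday's tank, X equals the drain constant times the mean time, L and the balance at the outlet. With red's late L of 27.5%, our reckoning gives X 31.1% and a share of 46.9%, higher than red's 38.5% at 5.00 min, which is Saturday's recipe.

The forecast names Friday's, with 37.5%, 42%, 46% and 42% in the order asked, taking X as “the slow, irreversible drain”.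

The flask gives 35.8%, 41.2%, 44.1% and 41.2%, so Friday's leads by 2.9 points, while the side-by-side fit answers none.

    E + L → X (k = 0.110 /M/s)
    J + E ⇌ Q (K = 12.0 /M, k = 3.20 /M/s)
    J ⇌ G (K = 0.390, k = 0.0250 /s)
    J ⇌ L (K = 1.10, k = 0.190 /s)

Saturday's share at 50.0 min reads 16.0%; taking X at the 0.7 of the J charged that E allows, that share means L of 13.4%, and the drain constant then gives E not yet in X a decay time of 12.9 min, shorter than the run.

The readings are calculated with constants of no real substance, and the scatter is random.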